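**Plan**
- Labdane numbering is used throughout (ring A = C1–C5 and C10; ring B = C5–C10). The target is cut at C13=C14 (phosphonate olefination), at the isopropylidene C=C (Wittig), at C4–C18 and C4–CH3 (enolate alkylations of a C3 ketone that is later removed), at C8–CH3 (Negishi), at C7–C8/C8–C9 (one-carbon insertion) and at C9–C11 (B-alkyl Suzuki).
- Enabling feature: the tetrasubstituted C8=C9 alkene of ring B beside quaternary C10. Without C8, ring B is the cyclopentene (C5, C6, C7, C9, C10 with C7=C9) of a Hajos–Parrish hydrindene; dibromocarbene inserts C8 there and leaves a bromine on it as the handle for the C8 methyl.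
- Forward order: ring A and C10 come with (S)-Hajos–Parrish ketone 1; the masked C11–C13 chain is joined to C9; ring B is enlarged from five to six members; then C8-Me, C4-Me, reductive allylation, C3 deoxygenation and two chain olefinations.
- Stereochemistry: C10 is bought with 1; H5 (α, trans fusion) comes from axial protonation in the Li/NH3 reduction; C4 comes from allylation of the resulting enolate on the α face, anti to the C10 methyl; the C13 alkene is E by thermodynamic control in the phosphonate olefination.

Key step: step 5

Remark and assumption: the same numbering is applied to the hydrindenes (which lack C8), α is the face opposite the C10 methyl, and "ketal chain" means 2-(2-methyl-1,3-dioxolan-2-yl)ethyl on C9. Sodium tribromoacetate is assumed to be used as the purchased salt (or made beforehand from commercial tribromoacetic acid and NaOH).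

**Step 1**
Reactants: 1 (S)-Hajos–Parrish ketone; 2 ethane-1,2-dithiol
Product: 3 C3 1,3-dithiolane of 1 (C4=C5 kept; C9 ketone free)
Conditions: HS(CH2)2SH, TsOH·H2O (cat.), AcOH, rt
Reagents that add atoms: ethane-1,2-dithiol (2), SCCS
Why: Acid-catalysed thioketalisation of an ene-dione selects the conjugated carbonyl (allyl-stabilised thionium ion) over the neopentyl cyclopentanone and, unlike O-ketalisation, leaves C4=C5 in place, so the enone is masked against base while the C9 ketone stays available.

**Step 2**
Reactants: 3 C3 dithiolane ketone; 4 N-phenylbis(trifluoromethanesulfonimide)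
Product: 6 C9 enol triflate (C7=C9–OTf) of the C3 dithiolane, via potassium enolate 5 (not isolated)
Conditions: KN(SiMe3)2, THF, −78 °C; then PhNTf2, −78 → 0 °C
Reagents that add atoms: N-phenylbis(trifluoromethanesulfonimide) (4), O=S(=O)(N(c1ccccc1)S(=O)(=O)C(F)(F)F)C(F)(F)F
Why: The C9 ketone can enolise only towards C7 because C10 is quaternary, so O-triflation of the enolate (enol triflate formation) should give a single regioisomer.

**Step 3**
Reactants: 6 C9 enol triflate; 7 2-methyl-2-vinyl-1,3-dioxolane
Product: 9 C3 dithiolane of the hydrinda-4,7(9)-diene carrying the ketal chain on C9, via alkylborane 8 (not isolated)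
Conditions: 7, 9-BBN, THF, 0 °C → rt; then 6, Pd(dppf)Cl2 (cat.), K3PO4 (aq), DMF, rt → 50 °C
Reagents that add atoms: 2-methyl-2-vinyl-1,3-dioxolane (7), C=CC1(C)OCCO1
Why: 9-BBN places boron on the terminal carbon of 7 and the primary alkylborane couples with the enol triflate in a B-alkyl Suzuki–Miyaura reaction, forming C9–C11 while no base-sensitive enone is present (dithioketals and ketals are tolerated).

**Step 4**
Reactants: 9 dithiolane diene; 10 iodomethane
Product: 11 hydrinda-4,7(9)-dien-3-one with 10β-methyl and the ketal chain on C9
Conditions: MeI, CaCO3, MeCN/H2O, 45 °C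
Reagents that add atoms: water, O
Why: S-Methylation makes the dithiolane a leaving group and buffered hydrolysis (alkylative dethioketalisation) should return the conjugated enone under neutral conditions that spare the dioxolane and the C7=C9 alkene.

**Step 5**
Reactants: 11 hydrindadienone; 12 sodium tribromoacetate
Product: 14 7α,8-dibromo-decalin-4,8-dien-3-one with 10β-methyl and the ketal chain on C9, via dibromocyclopropane 13 (not isolated)
Conditions: CBr3CO2Na (excess, in portions), DME, 80 °C; then PhMe, 100 °C
Reagents that add atoms: sodium tribromoacetate (12), [Na+].[O-]C(=O)C(Br)(Br)Br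
Why: Heating 12 expels CO2 and bromide to give singlet :CBr2, which adds in a concerted [2+1] fashion (the mode by which the three-membered ring closes) to the only electron-rich alkene of 11, the trisubstituted C7=C9 bond, from the α face opposite the C10 methyl to give 13. On further warming 13 should undergo the disrotatory two-electron electrocyclic opening of a cyclopropyl halide, in which the endo bromide (cis to C6 and C10) leaves as the C7–C9 bond breaks, so ring B arises by enlargement of the five-membered ring, with C8 now bonded to C7 and C9 in a six-membered ring. The resulting 2-bromoallyl cation (C7–C8–C9) is recaptured by bromide at secondary C7, because C9 is tertiary and neopentyl-like beside quaternary C10 and because this leaves the more substituted C8=C9 alkene, to which allylic bromides equilibrate on heating in any case. The closest known reaction type is dihalocarbene addition to cyclopentenes followed by thermal or silver-assisted rearrangement of the 6,6-dihalobicyclo[3.1.0]hexanes to 2,3-dihalocyclohexenes. The one new stereocentre, C7, should be α because the ion pair collapses on the face from which bromide left, but its configuration is of no consequence since C7 becomes CH2 in step 6. The step needs chemoselectivity for C7=C9 over the enone and regioselective bromide return, and these are secured by the electron-poor C4=C5 bond facing an electrophilic carbene, by the neutral base-free carbene source and by the substitution at C9/C10.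

**Step 6**
Reactants: 14 7α,8-dibromo dienone
Product: 15 8-bromo-decalin-4,8-dien-3β-ol with 10β-methyl and the ketal chain on C9 (3α epimer may accompany it)
Conditions: LiAlH4, THF, 0 °C → rt
Reagents that add atoms: none
Why: LiAlH4 reduces the enone carbonyl by 1,2-addition and displaces the secondary allylic C7 bromide by direct SN2 hydride attack (SN2′ attack at fully substituted C9 is blocked), while the vinylic C8 bromide and the ketal are inert and the C3 configuration is erased in step 7.

**Step 7**
Reactants: 15 bromo allylic alcohol
Product: 16 8-bromo-decalin-4,8-dien-3-one with 10β-methyl and the ketal chain on C9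
Conditions: MnO2, CH2Cl2, rt
Reagents that add atoms: none
Why: MnO2 oxidises allylic alcohols selectively, restoring the C3 enone needed for the ring A alkylations without touching the vinylic bromide.

**Step 8**
Reactants: 16 bromo dienone; 17 dimethylzinc
Product: 18 8-methyl-decalin-4,8-dien-3-one with 10β-methyl and the ketal chain on C9
Conditions: Me2Zn, Pd(dppf)Cl2 (cat.), 1,4-dioxane, 80 °C
Reagents that add atoms: dimethylzinc (17), C[Zn]C
Why: Negishi coupling of the vinylic bromide with Me2Zn tolerates the enone and has no β-hydride pathway, so the hindered tetrasubstituted C8=C9 alkene should be completed with its methyl group.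

**Step 9**
Reactants: 18 8-methyl dienone; 10 iodomethane
Product: 21 4,8-dimethyl-decalin-4,8-dien-3-one with 10β-methyl and the ketal chain on C9, via potassium dienolate 19 (not isolated), via 4-methyl Δ5 ketone 20 (not isolated)
Conditions: KOtBu (1 equiv), tBuOH/THF, rt; MeI (1 equiv), 0 °C; then NaOMe (cat.), MeOH, rt
Reagents that add atoms: iodomethane (10), CI
Why: γ-Deprotonation at C6 gives the extended dienolate, which is alkylated at its α-carbon C4 (classical α-methylation of a Δ4-3-ketone through the thermodynamic dienolate), and base then returns the double bond to conjugation.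

**Step 10**
Reactants: 21 4-methyl enone; 22 allyl bromide
Product: 24 4α-allyl-4β,8,10β-trimethyl-5α-decal-8-en-3-one with the ketal chain on C9, via lithium enolate 23 (not isolated)
Conditions: Li (2.2 equiv), H2O (1 equiv), NH3(l)/THF, −78 → −33 °C; then allyl bromide, −33 °C
Reagents that add atoms: allyl bromide (22), C=CCBr
Why: Dissolving-metal reductive alkylation gives the C3–C4 lithium enolate regiospecifically, C5 being protonated axially from the α face so that H5 is trans to the C10 methyl, and allyl bromide then attacks C4 from the α face, away from the 1,3-diaxial C10 methyl, which makes allyl the 4α (C18) substituent and leaves the methyl 4β.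

**Step 11**
Reactants: 24 4α-allyl ketone
Product: 26 4α-allyl-4β,8,10β-trimethyl-5α-decal-8-ene with the ketal chain on C9, via hydrazone 25 (not isolated)
Conditions: N2H4·H2O, KOH, diethylene glycol, 130 °C then 200 °C
Reagents that add atoms: none
Why: Wolff–Kishner reduction (Huang-Minlon procedure) removes the C3 carbonyl as is routine for 4,4-disubstituted 3-ketones of terpenoids, and the ketal, the isolated alkenes and the non-epimerisable C4, C5 and C10 centres should withstand hot KOH.

**Step 12**
Reactants: 26 4α-allyl decalin
Product: 28 4α-(3-hydroxypropyl)-4β,8,10β-trimethyl-5α-decal-8-ene with the ketal chain on C9, via alkylborane 27 (not isolated)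
Conditions: 9-BBN, THF, 0 °C → rt; then NaOH (aq), H2O2, 0 °C → rt
Reagents that add atoms: hydrogen peroxide, OO
Why: 9-BBN hydroborates only the monosubstituted terminal alkene with anti-Markovnikov regiochemistry, the tetrasubstituted C8=C9 bond being inert, and alkaline peroxide gives the primary alcohol (hydroboration–oxidation).

**Step 13**
Reactants: 28 primary alcohol
Product: 29 4α-(3-oxopropyl)-4β,8,10β-trimethyl-5α-decal-8-ene with the ketal chain on C9
Conditions: Dess–Martin periodinane, NaHCO3, CH2Cl2, 0 °C → rt
Reagents that add atoms: none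
Why: Dess–Martin oxidation under bicarbonate buffer should stop at the aldehyde and keep the dioxolane intact.

**Step 14**
Reactants: 29 aldehyde; 30 isopropyltriphenylphosphonium iodide
Product: 31 4α-(4-methylpent-3-enyl)-4β,8,10β-trimethyl-5α-decal-8-ene with the ketal chain on C9
Conditions: iPrPPh3I, n-BuLi, THF, 0 °C; then 29, −78 °C → rt
Reagents that add atoms: isopropyltriphenylphosphonium iodide (30), CC(C)[P+](c1ccccc1)(c1ccccc1)c1ccccc1.[I-]
Why: Wittig reaction of the unhindered aldehyde with the non-stabilised isopropylidene ylide installs the terminal trisubstituted alkene, for which no E/Z question arises.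

**Step 15**
Reactants: 31 dioxolane
Product: 32 methyl ketone, 4-[4α-(4-methylpent-3-enyl)-4β,8,10β-trimethyl-5α-decal-8-en-9-yl]butan-2-one
Conditions: 1 M HCl (aq), THF, rt
Reagents that add atoms: water, O
Why: Dilute aqueous acid hydrolyses the dioxolane (acetal hydrolysis) to the C13 methyl ketone far faster than it hydrates or cyclises the tri- and tetrasubstituted alkenes.

**Step 16**
Reactants: 32 methyl ketone; 33 triethyl phosphonoacetate
Product: 34 ethyl (2E)-ester of the target acid
Conditions: (EtO)2P(O)CH2CO2Et, NaH, THF, 0 °C; then 32, 65 °C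
Reagents that add atoms: triethyl phosphonoacetate (33), CCOC(=O)CP(=O)(OCC)OCC
Why: Horner–Wadsworth–Emmons olefination of the methyl ketone with the stabilised phosphonate anion is reversible at the addition stage and should therefore favour the (E)-enoate with the ester trans to the larger CH2 substituent, the minor (Z)-isomer being removable by chromatography.

**Step 17**
Reactants: 34 ethyl ester
Product: 35 target acid CNP0237483.2
Conditions: LiOH, THF/MeOH/H2O, 50 °C; then 1 M HCl
Reagents that add atoms: lithium hydroxide, [Li+].[OH-]
Why: Saponification followed by acidification gives the carboxylic acid, and the trisubstituted E alkene and the three stereocentres are not affected by hydroxide at this temperature.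

**Compound list**
1 | (S)-Hajos–Parrish ketone, (7aS)-7a-methyl-2,3,7,7a-tetrahydro-1H-indene-1,5(6H)-dione (C3 enone carbonyl, C4=C5, C9 ketone, 10β-methyl) | O=C1C=C2CCC(=O)[C@@]2(C)CC1 | starting material
2 | ethane-1,2-dithiol | SCCS | starting material
3 | C3 1,3-dithiolane of 1 (spiro dithiolane at C3, C4=C5 kept, C9 ketone free) | C12(SCCS1)C=C3CCC(=O)[C@@]3(C)CC2 | intermediate
4 | N-phenylbis(trifluoromethanesulfonimide) | O=S(=O)(N(c1ccccc1)S(=O)(=O)C(F)(F)F)C(F)(F)F | starting material
5 | potassium C7=C9 enolate of 3 | C12(SCCS1)C=C3CC=C([O-])[C@@]3(C)CC2.[K+] | intermediate (not isolated)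
6 | C9 enol triflate of 3 (C7=C9–OSO2CF3, C3 dithiolane, C4=C5) | C12(SCCS1)C=C3CC=C(OS(=O)(=O)C(F)(F)F)[C@@]3(C)CC2 | intermediate
7 | 2-methyl-2-vinyl-1,3-dioxolane | C=CC1(C)OCCO1 | starting material
8 | B-[2-(2-methyl-1,3-dioxolan-2-yl)ethyl]-9-borabicyclo[3.3.1]nonane | CC1(CCB2C3CCCC2CCC3)OCCO1 | intermediate (not isolated)
9 | C3 dithiolane of the 10β-methylhydrinda-4,7(9)-diene with 2-(2-methyl-1,3-dioxolan-2-yl)ethyl on C9 | C12(SCCS1)C=C3CC=C(CCC4(C)OCCO4)[C@@]3(C)CC2 | intermediate
10 | iodomethane | CI | starting material
11 | 10β-methylhydrinda-4,7(9)-dien-3-one with 2-(2-methyl-1,3-dioxolan-2-yl)ethyl on C9 | O=C1C=C2CC=C(CCC3(C)OCCO3)[C@@]2(C)CC1 | intermediate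
12 | sodium tribromoacetate | [Na+].[O-]C(=O)C(Br)(Br)Br | starting material
13 | 8,8-dibromocyclopropane fused across C7–C9 of 11 on the α face (7β-H, C9 chain β) | O=C1C=C2C[C@H]3C(Br)(Br)[C@@]3(CCC4(C)OCCO4)[C@@]2(C)CC1 | intermediate (not isolated)
14 | 7α,8-dibromo-10β-methyldecalin-4,8-dien-3-one with the ketal chain on C9 | O=C1C=C2C[C@@H](Br)C(Br)=C(CCC3(C)OCCO3)[C@@]2(C)CC1 | intermediate
15 | 8-bromo-10β-methyldecalin-4,8-dien-3β-ol with the ketal chain on C9 | O[C@@H]1C=C2CCC(Br)=C(CCC3(C)OCCO3)[C@@]2(C)CC1 | intermediate
16 | 8-bromo-10β-methyldecalin-4,8-dien-3-one with the ketal chain on C9 | O=C1C=C2CCC(Br)=C(CCC3(C)OCCO3)[C@@]2(C)CC1 | intermediate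
17 | dimethylzinc | C[Zn]C | starting material
18 | 8,10β-dimethyldecalin-4,8-dien-3-one with the ketal chain on C9 | O=C1C=C2CCC(C)=C(CCC3(C)OCCO3)[C@@]2(C)CC1 | intermediate
19 | potassium 3,5-dienolate of 18 | [K+].[O-]C1=CC2=CCC(C)=C(CCC3(C)OCCO3)[C@@]2(C)CC1 | intermediate (not isolated)
20 | 4,8,10β-trimethyldecalin-5,8-dien-3-one with the ketal chain on C9 (C4 epimers) | O=C1C(C)C2=CCC(C)=C(CCC3(C)OCCO3)[C@@]2(C)CC1 | intermediate (not isolated)
21 | 4,8,10β-trimethyldecalin-4,8-dien-3-one with the ketal chain on C9 | O=C1C(C)=C2CCC(C)=C(CCC3(C)OCCO3)[C@@]2(C)CC1 | intermediate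
22 | allyl bromide | C=CCBr | starting material
23 | lithium C3=C4 enolate of the 5α-H (trans-fused) 4,8,10β-trimethyldecal-8-en-3-one | [Li+].[O-]C1=C(C)[C@@H]2CCC(C)=C(CCC3(C)OCCO3)[C@@]2(C)CC1 | intermediate (not isolated)
24 | 4α-allyl-4β,8,10β-trimethyl-5α-decal-8-en-3-one with the ketal chain on C9 | C=CC[C@]1(C)C(=O)CC[C@]2(C)C(CCC3(C)OCCO3)=C(C)CC[C@@H]12 | intermediate
25 | C3 hydrazone of 24 | C=CC[C@]1(C)C(=NN)CC[C@]2(C)C(CCC3(C)OCCO3)=C(C)CC[C@@H]12 | intermediate (not isolated)
26 | 4α-allyl-4β,8,10β-trimethyl-5α-decal-8-ene with the ketal chain on C9 | C=CC[C@]1(C)CCC[C@]2(C)C(CCC3(C)OCCO3)=C(C)CC[C@@H]12 | intermediate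
27 | B-alkyl-9-borabicyclo[3.3.1]nonane from hydroboration of the allyl terminus of 26 | B1(C2CCCC1CCC2)CCC[C@]3(C)CCC[C@]4(C)C(CCC5(C)OCCO5)=C(C)CC[C@@H]34 | intermediate (not isolated)
28 | 4α-(3-hydroxypropyl)-4β,8,10β-trimethyl-5α-decal-8-ene with the ketal chain on C9 | OCCC[C@]1(C)CCC[C@]2(C)C(CCC3(C)OCCO3)=C(C)CC[C@@H]12 | intermediate
29 | 4α-(3-oxopropyl)-4β,8,10β-trimethyl-5α-decal-8-ene with the ketal chain on C9 | O=CCC[C@]1(C)CCC[C@]2(C)C(CCC3(C)OCCO3)=C(C)CC[C@@H]12 | intermediate
30 | isopropyltriphenylphosphonium iodide | CC(C)[P+](c1ccccc1)(c1ccccc1)c1ccccc1.[I-] | starting material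
31 | 4α-(4-methylpent-3-enyl)-4β,8,10β-trimethyl-5α-decal-8-ene with the ketal chain on C9 | CC(C)=CCC[C@]1(C)CCC[C@]2(C)C(CCC3(C)OCCO3)=C(C)CC[C@@H]12 | intermediate
32 | 4-[4α-(4-methylpent-3-enyl)-4β,8,10β-trimethyl-5α-decal-8-en-9-yl]butan-2-one | CC(C)=CCC[C@]1(C)CCC[C@]2(C)C(CCC(C)=O)=C(C)CC[C@@H]12 | intermediate
33 | triethyl phosphonoacetate | CCOC(=O)CP(=O)(OCC)OCC | starting material
34 | ethyl (2E)-3-methyl-5-[4α-(4-methylpent-3-enyl)-4β,8,10β-trimethyl-5α-decal-8-en-9-yl]pent-2-enoate | CC(C)=CCC[C@]1(C)CCC[C@]2(C)C(CC/C(C)=C/C(=O)OCC)=C(C)CC[C@@H]12 | intermediate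
35 | (2E)-3-methyl-5-[(4aS,5S,8aS)-2,5,8a-trimethyl-5-(4-methylpent-3-en-1-yl)-3,4,4a,5,6,7,8,8a-octahydronaphthalen-1-yl]pent-2-enoic acid (CNP0237483.2) | CC(C)=CCC[C@]1(C)CCC[C@]2(C)C(CC/C(C)=C/C(=O)O)=C(C)CC[C@@H]12 | target

**Count**
Total steps: 17. Longest linear sequence: 17 steps, from 1 to 35; all other partners are purchased and alkylborane 8 is made in the flask.

**Steps most likely to fail**

Step 5. The allylic bromide may lose HBr towards a fully conjugated bromotrienone during the thermal opening, because the C6 hydrogens are vinylogously acidified by the enone. CBr3− may also attack the enone carbonyl, and the cyclopropane may open incompletely. In that case C8 would be inserted next to the C9 carbonyl at an earlier stage, setting out from dithiolane ketone 3. Trimethylsilyldiazomethane with BF3·OEt2 (CH2Cl2, −78 °C) is expected to give, by migration of the less substituted C7 methylene, the C8-silylated ring-enlarged ketone F1. This loses silicon on dilute acid work-up to give the six-membered C9 ketone F2. LiN(iPr)2 and MeI methylate its only enolisable position to give the 8-methyl ketone F3. KN(SiMe3)2 and PhNTf2 then give the tetrasubstituted C8=C9 enol triflate F4. B-alkyl Suzuki coupling with alkylborane 8 gives the dithiolane-protected 8-methyl diene F5, and MeI/CaCO3 hydrolysis of its dithiolane returns to the route at enone 18.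

Step 9. The dienolate may be methylated twice, to the 4,4-dimethyl Δ5 ketone, or on oxygen. The methyl group would then be brought to C4 as a sulfur-bearing one-carbon unit, setting out from enone 18. Aqueous formaldehyde, thiophenol and Et3N in refluxing EtOH should give the 4-(phenylsulfanylmethyl) enone F6; this α-thiomethylation cannot go twice because the product keeps no α-hydrogen and stays conjugated. Deactivated Raney nickel in acetone then cleaves the C–S bond and returns to the route at 21.

Step 10. The enolate may be protonated or may equilibrate towards C2 before it is alkylated, and O-allylation may compete. The C4–C18 bond would then be made by decarboxylative allylation, setting out from 21. Li/NH3 reduction as in step 10, removal of ammonia and trapping of enolate 23 in THF with allyl chloroformate give the allyl enol carbonate F7. Pd(PPh3)4 in THF then triggers the Tsuji allylation, in which the enolate and the allyl–palladium partner are generated together and regiospecifically at C4. The same α-face preference is expected, and the sequence returns to the route at 24.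

**Further compounds**
F1 | step 5 | C8-trimethylsilyl ring-enlarged ketone (C3 dithiolane, C4=C5, C9 ketone, C8 bearing SiMe3) | C12(SCCS1)C=C3CCC([Si](C)(C)C)C(=O)[C@@]3(C)CC2
F2 | step 5 | 10β-methyldecal-4-ene-3,9-dione 3-dithiolane (six-membered ring B, C9 ketone) | C12(SCCS1)C=C3CCCC(=O)[C@@]3(C)CC2
F3 | step 5 | 8,10β-dimethyldecal-4-ene-3,9-dione 3-dithiolane (C8 epimers) | C12(SCCS1)C=C3CCC(C)C(=O)[C@@]3(C)CC2
F4 | step 5 | C8=C9 enol triflate of F3 | C12(SCCS1)C=C3CCC(C)=C(OS(=O)(=O)C(F)(F)F)[C@@]3(C)CC2
F5 | step 5 | C3 dithiolane of 18 | C12(SCCS1)C=C3CCC(C)=C(CCC4(C)OCCO4)[C@@]3(C)CC2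
F6 | step 9 | 4-(phenylsulfanylmethyl) derivative of 18 | O=C1C(CSc2ccccc2)=C2CCC(C)=C(CCC3(C)OCCO3)[C@@]2(C)CC1
F7 | step 10 | allyl enol carbonate of enolate 23 (C3–OCO2CH2CH=CH2, C3=C4, 5α-H) | C=CCOC(=O)OC1=C(C)[C@@H]2CCC(C)=C(CCC3(C)OCCO3)[C@@]2(C)CC1
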